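The cyclohexane ring (C1 bears the side chain, C4 the CH3/Cl pair, C5 the Br; C8 is the tertiary carbinol carbon) is grown from a cyclopentane. A vinylogous Mukaiyama–Michael addition of the silyloxyfuran of α-angelica lactone to cyclopentenone sets C1 and C8 and leaves a silyl enol ether at C4=C6; cyclopropanation adds C5. The key Fe(III) ring expansion of this 1-siloxybicyclo[3.1.0]hexane cuts the shared C4–C6 bond: it exploits the C4–C5–C6 segment, turns the 1,3-related C4/C1 into the 1,4 pair of the target ring, and leaves a C5=C6 enone that keeps C1 stereogenic. An epoxide–bromohydrin–bromonium relay then sets the diequatorial Br/Cl pair.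

Key step: step 5

Remark on numbering: C2, C3 and C6 are the ring CH2 groups, with C6 between C1 and C5. C8–C11 run from the tertiary carbinol carbon to the allylic carbinol carbon.

Assumption: the antipode of the chiral catalyst in step 2 that gives the drawn enantiomer must be found by experiment. Both antipodes are accessible.

Step 1
Reactants: 1 α-angelica lactone
Product: 2 5-methyl-2-(trimethylsilyloxy)furan
Conditions: TMSOTf, Et3N, Et2O, 0 °C
Reagents that add atoms: trimethylsilyl triflate, C[Si](C)(C)OS(=O)(=O)C(F)(F)F
Why: Soft enolisation and O-silylation of the β,γ-butenolide (silyl dienol ether formation) gives the aromatic silyloxyfuran, and no stereocenter forms.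

Step 2
Reactants: 2 5-methyl-2-(trimethylsilyloxy)furan; 3 cyclopent-2-en-1-one
Product: 4 (5R)-5-methyl-5-[(1S)-3-(trimethylsilyloxy)cyclopent-2-en-1-yl]furan-2(5H)-one
Conditions: chiral imidodiphosphorimidate acid (2 mol %, silylated in situ), toluene, −78 to −40 °C; filtration through neutral alumina
Reagents that add atoms: none
Why: In this catalytic asymmetric vinylogous Mukaiyama–Michael addition (silylium/chiral-anion catalysis) the furan attacks through its methyl-bearing carbon (C8) at the enone β-carbon (C1), the chiral anion selects the enone face (C1), an open antiperiplanar transition state with the furan ring turned away from the cyclopentene and only CH3 above it should set C8 relative to C1, and silyl transfer leaves the enol ether regiospecifically at C4=C6.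

Step 3
Reactants: 4 silyl enol ether
Product: 5 (5R)-5-methyl-5-[1-(trimethylsilyloxy)bicyclo[3.1.0]hexan-4-yl]furan-2(5H)-one, CH2 bridge (C5) anti to the butenolide, C1 as in 4
Conditions: Et2Zn, CH2I2, CH2Cl2, 0 °C
Reagents that add atoms: diiodomethane, ICI
Why: In the Furukawa–Simmons–Smith cyclopropanation the electrophilic zinc carbenoid takes the electron-rich enol ether rather than the butenolide C=C and adds anti to the C1 substituent, and both new centres (C4, C6) vanish again in step 5.

Step 4
Reactants: 5 siloxycyclopropane butenolide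
Product: 6 (5R)-5-methyl-5-[1-(trimethylsilyloxy)bicyclo[3.1.0]hexan-4-yl]dihydrofuran-2(3H)-one, ring stereochemistry as in 5
Conditions: H2 (1 atm), Pd/C, EtOAc, rt
Reagents that add atoms: none
Why: Heterogeneous hydrogenation saturates the only remaining C=C (C9=C10), the siloxycyclopropane and quaternary C8 are untouched, and no stereocenter forms.

Step 5
Reactants: 6 siloxycyclopropane lactone
Product: 8 (5R)-5-methyl-5-[(1S)-4-oxocyclohex-2-en-1-yl]dihydrofuran-2(3H)-one, via β-chloro ketone 7 (not isolated)
Conditions: FeCl3 (2.2 equiv), DMF, 0 °C to rt; then NaOAc, MeOH, 60 °C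
Reagents that add atoms: none
Why: FeCl3 oxidises the siloxycyclopropane with loss of Me3SiCl to the cyclopropyloxy radical, whose β-scission breaks the shared C4–C6 bond, so that C4 becomes the ketone and the five-membered ring C1–C2–C3–C4–C6 opens out to the six-membered ring C1–C2–C3–C4–C5–C6 with a secondary radical at C6; chlorine-atom transfer from a second FeCl3 gives 7 and NaOAc eliminates HCl (E1cB) to give 8. The closest known reaction is the Ito–Saegusa one-carbon ring expansion of 1-siloxybicyclo[n.1.0]alkanes to 2-cycloalkenones. No ring is closed in this step: the ring grows because the zero-atom bridge of the bicycle is cut. No stereocenter is formed in 8 (the C–Cl centre of 7 is lost again), and C1 and C8 are spectators. The step needs cleavage of the central bond rather than the outer C4–C5 bond, which is secured by formation of a secondary instead of a primary radical and by the larger strain release, and it needs the new carbon on the C6 side of the carbonyl group, which is secured by the enol ether position fixed in step 2. The 1,3-relation C4/C1 thus becomes the 1,4-relation of the target ring, and the C5=C6 double bond keeps C1 stereogenic.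

Step 6
Reactants: 8 enone
Product: 10 (4S)-4-[(2R)-2-methyl-5-oxotetrahydrofuran-2-yl]cyclohex-1-en-1-yl trifluoromethanesulfonate, via lithium enolate 9 (not isolated)
Conditions: L-Selectride (1.05 equiv), THF, −78 °C; then PhNTf2, −78 to 0 °C
Reagents that add atoms: N-phenylbis(trifluoromethanesulfonimide), O=S(=O)(N(c1ccccc1)S(=O)(=O)C(F)(F)F)C(F)(F)F
Why: 1,4-Reduction of the β-unsubstituted cyclohexenone gives the enolate only at C4=C5 and O-triflation (enolate trapping) fixes this regiochemistry, so that C1 stays stereogenic, while the lactone is not attacked at −78 °C.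

Step 7
Reactants: 10 enol triflate
Product: 11 (5R)-5-methyl-5-[(1S)-4-methylcyclohex-3-en-1-yl]dihydrofuran-2(3H)-one
Conditions: MeMgBr (1.3 equiv), Fe(acac)3 (5 mol %), THF–NMP, −30 °C
Reagents that add atoms: methylmagnesium bromide, C[Mg]Br
Why: Iron-catalysed (Kochi–Fürstner) cross-coupling of the alkenyl triflate is faster than Grignard addition to the lactone and places the C4 methyl group with the double bond fixed at C4=C5.

Step 8
Reactants: 11 methylcyclohexene lactone
Product: 12 (5R)-5-methyl-5-[(1R,3S,6S)-6-methyl-7-oxabicyclo[4.1.0]heptan-3-yl]dihydrofuran-2(3H)-one (epoxide oxygen anti to the lactone substituent)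
Conditions: D-fructose-derived Shi ketone (30 mol %), Oxone, K2CO3, Bu4NHSO4, MeCN–DMM/aq. Na2B4O7–EDTA, 0 °C
Reagents that add atoms: potassium peroxymonosulfate (Oxone), [K+].[O-]S(=O)(=O)OO
Why: The Shi asymmetric epoxidation (dioxirane, spiro transition state) is reagent-controlled on trisubstituted alkenes, and the D-fructose-derived ketone should deliver oxygen to the ring face anti to the C1 substituent, which sets C4 and C5.

Step 9
Reactants: 12 epoxide
Product: 13 (5R)-5-[(1S,3R,4R)-4-bromo-3-hydroxy-4-methylcyclohexyl]-5-methyldihydrofuran-2(3H)-one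
Conditions: anhydrous HBr (1.05 equiv), CH2Cl2, −78 °C
Reagents that add atoms: hydrogen bromide, Br
Why: In this acid-mediated epoxide opening the Markovnikov and the trans-diaxial (Fürst–Plattner) preferences coincide, so bromide attacks tertiary C4 with inversion from the face of the C1 substituent and gives the diaxial tertiary bromide/secondary alcohol.

Step 10
Reactants: 13 bromohydrin
Product: 17 (5R)-5-[(1S,3S,4S)-3-bromo-4-chloro-4-methylcyclohexyl]-5-methyldihydrofuran-2(3H)-one, via chlorosulfite 14 (not isolated), via bromonium chloride 15 (not isolated), via diaxial iso-bromochloride 16 (not isolated)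
Conditions: SOCl2 (1.2 equiv), CH2Cl2, 0 °C to rt; then MeCN, 80 °C
Reagents that add atoms: thionyl chloride, O=S(Cl)Cl
Why: In this deoxychlorination with anchimeric assistance the antiperiplanar axial bromine expels the chlorosulfite to give the bromonium ion on the face syn to the C1 substituent, chloride opens it anti either at tertiary C4 (17 directly, 1,2-bromine shift) or at C5 (diaxial 16), and heating in a polar solvent should move 16 to the diequatorial tertiary chloride 17 by the known diaxial-to-diequatorial (type I dyotropic) rearrangement of vicinal dihalides, so that C4 and C5 both derive from the epoxide of step 8.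

Step 11
Reactants: 17 bromochloro lactone
Product: 18 (6R)-6-[(1S,3S,4S)-3-bromo-4-chloro-4-methylcyclohexyl]-6-hydroxy-2-methylhept-1-en-3-one
Conditions: isopropenyllithium (1.1 equiv, from 2-bromopropene and t-BuLi), THF–Et2O, −78 °C; AcOH quench at −78 °C
Reagents that add atoms: isopropenyllithium, [Li]C(C)=C, made from 2-bromopropene, CC(Br)=C
Why: Single addition of an alkenyllithium to a γ-lactone works because the lactolate survives at −78 °C and collapses to the γ-hydroxy enone only on work-up, and both equatorial C–halogen bonds lack an antiperiplanar hydrogen, which slows E2.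

Step 12
Reactants: 18 hydroxy enone
Product: 19 (3R,6R)-6-[(1S,3S,4S)-3-bromo-4-chloro-4-methylcyclohexyl]-2-methylhept-1-ene-3,6-diol (target)
Conditions: (S)-Me-CBS (20 mol %), catecholborane (2.5 equiv), toluene, −78 °C; MeOH quench
Reagents that add atoms: none
Why: In the Corey–Bakshi–Shibata reduction, with isopropenyl as the large and the CH2 chain as the small group, the (S)-oxazaborolidine should deliver hydride to give the (R)-allylic alcohol at C11, 1,2-selectively and without touching C–Br or C–Cl.

Compound list
1 | α-angelica lactone (5-methylfuran-2(3H)-one) | CC1=CCC(=O)O1 | starting material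
2 | 5-methyl-2-(trimethylsilyloxy)furan | Cc1ccc(O[Si](C)(C)C)o1 | intermediate
3 | cyclopent-2-en-1-one | O=C1CCC=C1 | starting material
4 | (5R)-5-methyl-5-[(1S)-3-(trimethylsilyloxy)cyclopent-2-en-1-yl]furan-2(5H)-one | O=C1C=C[C@@](C)(O1)[C@H]2CCC(O[Si](C)(C)C)=C2 | intermediate
5 | siloxycyclopropane butenolide, CH2 bridge anti to the butenolide | O=C1C=C[C@@](C)(O1)[C@H]2CC[C@]3(O[Si](C)(C)C)C[C@H]23 | intermediate
6 | siloxycyclopropane lactone (dihydro-5) | O=C1CC[C@@](C)(O1)[C@H]2CC[C@]3(O[Si](C)(C)C)C[C@H]23 | intermediate
7 | 5-(2-chloro-4-oxocyclohexyl)-5-methyldihydrofuran-2(3H)-one, C1 and C8 as in 6, epimers at C–Cl | O=C1CC[C@@](C)(O1)[C@H]2CCC(=O)CC2Cl | intermediate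
8 | (5R)-5-methyl-5-[(1S)-4-oxocyclohex-2-en-1-yl]dihydrofuran-2(3H)-one | O=C1CC[C@@](C)(O1)[C@H]2CCC(=O)C=C2 | intermediate
9 | lithium enolate (C4=C5) of the dihydro ketone | O=C1CC[C@@](C)(O1)[C@H]2CCC([O-])=CC2.[Li+] | intermediate
10 | (4S)-4-[(2R)-2-methyl-5-oxotetrahydrofuran-2-yl]cyclohex-1-en-1-yl triflate | O=C1CC[C@@](C)(O1)[C@H]2CCC(OS(=O)(=O)C(F)(F)F)=CC2 | intermediate
11 | (5R)-5-methyl-5-[(1S)-4-methylcyclohex-3-en-1-yl]dihydrofuran-2(3H)-one | O=C1CC[C@@](C)(O1)[C@H]2CCC(C)=CC2 | intermediate
12 | C4–C5 epoxide, oxygen anti to the lactone substituent | O=C1CC[C@@](C)(O1)[C@H]2CC[C@]3(C)O[C@@H]3C2 | intermediate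
13 | (5R)-5-[(1S,3R,4R)-4-bromo-3-hydroxy-4-methylcyclohexyl]-5-methyldihydrofuran-2(3H)-one | O=C1CC[C@@](C)(O1)[C@H]2CC[C@@](C)(Br)[C@H](O)C2 | intermediate
14 | chlorosulfite of 13 | O=C1CC[C@@](C)(O1)[C@H]2CC[C@@](C)(Br)[C@H](OS(=O)Cl)C2 | intermediate
15 | C4–C5 bromonium chloride, bromine syn to the lactone substituent | O=C1CC[C@@](C)(O1)[C@H]2CC[C@@]3(C)[Br+][C@H]3C2.[Cl-] | intermediate
16 | (5R)-5-[(1S,3R,4R)-4-bromo-3-chloro-4-methylcyclohexyl]-5-methyldihydrofuran-2(3H)-one | O=C1CC[C@@](C)(O1)[C@H]2CC[C@@](C)(Br)[C@H](Cl)C2 | intermediate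
17 | (5R)-5-[(1S,3S,4S)-3-bromo-4-chloro-4-methylcyclohexyl]-5-methyldihydrofuran-2(3H)-one | O=C1CC[C@@](C)(O1)[C@H]2CC[C@](C)(Cl)[C@@H](Br)C2 | intermediate
18 | (6R)-6-[(1S,3S,4S)-3-bromo-4-chloro-4-methylcyclohexyl]-6-hydroxy-2-methylhept-1-en-3-one | C=C(C)C(=O)CC[C@@](C)(O)[C@H]1CC[C@](C)(Cl)[C@@H](Br)C1 | intermediate
19 | (3R,6R)-6-[(1S,3S,4S)-3-bromo-4-chloro-4-methylcyclohexyl]-2-methylhept-1-ene-3,6-diol | C=C(C)[C@H](O)CC[C@@](C)(O)[C@H]1CC[C@](C)(Cl)[C@@H](Br)C1 | target

Total step count: 12. Longest linear sequence: 12.

Steps most likely to fail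

Step 2. Possible failures are poor face selection on the enone, the wrong relative topicity between C8 and C1, or hydrolysis of the enol ether that carries the regiochemical label. The fallback sets out from 1 and 3 and comes back at 11.
- α-Angelica lactone 1 is added directly to 3 under iminium catalysis by a 9-amino-9-deoxy-epi-cinchona primary amine salt (direct vinylogous Michael addition). This gives the keto butenolide F1.
- Hydrogenation gives the keto lactone F2.
- The enol-ether label is now absent, so the other α-carbon is used. Kinetic deprotonation away from the branched C1 (LDA, TMSCl) gives the enol ether F3.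
- Et2Zn/CH3CHI2 gives the methyl-substituted siloxycyclopropane F4.
- FeCl3 gives the β-chloro ketone F5, and NaOAc gives the carvone-type enone F6. Here the inserted carbon is C4 with its methyl group, and the carbonyl carbon is C5.
- TsNHNH2 gives the tosylhydrazone F7. Catecholborane/NaOAc (allylic diazene, 1,5-hydrogen shift) moves the double bond to C4=C5 and returns to 11.

Step 10. Possible failures are return of the bromonium ion to the alkene by loss of electrophilic bromine, E1 loss of HX on heating, or an unfavourable position of the diaxial/diequatorial equilibrium. The fallback sets out from 11 and comes back at 16. It introduces the halogens in the reverse order.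
- NBS/H2O adds reversibly and gives the trans-diaxial Markovnikov bromohydrin F8.
- K2CO3 closes the epoxide syn to the lactone substituent, F9.
- LiCl/AcOH opens it trans-diaxially at secondary C5 to give the chlorohydrin F10.
- HBr/LiBr converts the axial tertiary alcohol into the axial tertiary bromide 16. Axial attack and shielding by the antiperiplanar chlorine reinforce each other.
- 16 is then equilibrated thermally to 17 as in step 10.

Step 11. Possible failures are a second addition to the liberated enone, base-induced loss of HBr or HCl, or bromine–lithium exchange. The fallback sets out from 17 and comes back at 18. The lactone is opened with MeNH(OMe)·HCl/i-PrMgCl at −20 °C to give the hydroxy Weinreb amide F11. Its magnesium chelate takes up only one equivalent of the less basic isopropenylmagnesium bromide and releases 18 on work-up.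

Further compounds
F1 | step 2 | 5-methyl-5-(3-oxocyclopentyl)furan-2(5H)-one, C1 and C8 as in 4 | O=C1C=C[C@@](C)(O1)[C@H]2CCC(=O)C2
F2 | step 2 | (5R)-5-methyl-5-[(1S)-3-oxocyclopentyl]dihydrofuran-2(3H)-one | O=C1CC[C@@](C)(O1)[C@H]2CCC(=O)C2
F3 | step 2 | kinetic trimethylsilyl enol ether of F2 (double bond away from C1) | O=C1CC[C@@](C)(O1)[C@H]2CC=C(O[Si](C)(C)C)C2
F4 | step 2 | 6-methyl-1-(trimethylsilyloxy)bicyclo[3.1.0]hexan-3-yl lactone, cyclopropane centres as a mixture | O=C1CC[C@@](C)(O1)[C@H]2CC3C(C)C3(O[Si](C)(C)C)C2
F5 | step 2 | 5-(3-chloro-4-methyl-5-oxocyclohexyl)-5-methyldihydrofuran-2(3H)-one, C1 and C8 as in F2 | O=C1CC[C@@](C)(O1)[C@H]2CC(Cl)C(C)C(=O)C2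
F6 | step 2 | (5R)-5-methyl-5-[(1S)-4-methyl-5-oxocyclohex-3-en-1-yl]dihydrofuran-2(3H)-one | O=C1CC[C@@](C)(O1)[C@H]2CC=C(C)C(=O)C2
F7 | step 2 | tosylhydrazone of F6 | O=C1CC[C@@](C)(O1)[C@H]2CC=C(C)C(=NNS(=O)(=O)c3ccc(C)cc3)C2
F8 | step 10 | trans-diaxial bromohydrin (C5–Br anti, C4–OH syn to the lactone substituent) | O=C1CC[C@@](C)(O1)[C@H]2CC[C@@](C)(O)[C@H](Br)C2
F9 | step 10 | C4–C5 epoxide, oxygen syn to the lactone substituent | O=C1CC[C@@](C)(O1)[C@H]2CC[C@@]3(C)O[C@H]3C2
F10 | step 10 | trans-diaxial chlorohydrin (C5–Cl anti, C4–OH syn to the lactone substituent) | O=C1CC[C@@](C)(O1)[C@H]2CC[C@@](C)(O)[C@H](Cl)C2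
F11 | step 11 | (4R)-4-[(1S,3S,4S)-3-bromo-4-chloro-4-methylcyclohexyl]-4-hydroxy-N-methoxy-N-methylpentanamide | CON(C)C(=O)CC[C@@](C)(O)[C@H]1CC[C@](C)(Cl)[C@@H](Br)C1
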